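Atom labels: C1 = CH–OBz next to the quaternary carbon, C2=C3 = ring alkene, C4 = second CH–OBz, C5 = CH–OH, C6 = quaternary C–OH, C7 = CH2OH on C6.
Enabling feature: the single carbocycle is a cyclohexene whose C1–O and C4–O bonds flank C2=C3 on the same face as C7, while C5–O and C6–O lie together on the opposite face. This is the imprint of an E,E-1,4-dioxygenated butadiene on a ring-locked Z-enediol ether whose carbonyl carbon (C7) sat under the diene.
Retrosynthesis: benzoates go back to acetates, the C5/C6 diol is masked as an acetonide and C7 is raised to an acyl oxazolidinone. C1–C6 and C4–C5 are then cut together, giving (E,E)-1,4-diacetoxybutadiene and a 1,3-dioxole-4-carbonyl imide.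
Forward order: the dioxole dienophile is built from glycerate acetonide (steps 1–4), the only carbocycle closes in step 5, and steps 6–9 adjust oxidation level and acyl groups.
Stereochemistry: diene geometry fixes C1/C4, the dioxole ring fixes C5/C6, the endo transition state links the two pairs, and the (R,R)-t-Bu-box copper catalyst sets the absolute sense. No later step breaks a bond at a stereocentre.

Key step: step 5

Notation: t-Bu-box = 2,2'-(propane-2,2-diyl)bis(4-tert-butyl-4,5-dihydro-1,3-oxazole); descriptors of all cyclohexene compounds use the atom labels above.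
Assumption: the sense of induction is extrapolated from the square-planar, s-cis chelate model of 3-acryloyloxazolidin-2-one, which calls for the (R,R) ligand for attack on the required face of C6; should the α-oxygen invert the reactive conformer, the (S,S) ligand is used with nothing else changed.

Step 1
Reactants: 1 methyl 2,2-dimethyl-1,3-dioxolane-4-carboxylate (racemate or either enantiomer)
Product: 3 methyl 2,2-dimethyl-4-(phenylselanyl)-1,3-dioxolane-4-carboxylate (racemic), via lithium enolate 2 (not isolated)
Conditions: LiN(i-Pr)2, THF, −78 °C; PhSeCl, −78 °C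
Reagents that add atoms: benzeneselenenyl chloride, Cl[Se]c1ccccc1
Why: α-Selenenylation of an ester enolate: at −78 °C enolate 2 resists β-elimination because the ring CH2–O bond lies near the nodal plane of the enolate π system (ring opening would be a reverse 5-endo-trig process), PhSeCl traps it rapidly at carbon, and the new quaternary centre forms as a racemate that the next step erases.

Step 2
Reactants: 3 methyl 2,2-dimethyl-4-(phenylselanyl)-1,3-dioxolane-4-carboxylate
Product: 5 methyl 2,2-dimethyl-1,3-dioxole-4-carboxylate, via selenoxide 4 (not isolated)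
Conditions: mCPBA (1 equiv), CH2Cl2, −78 °C; Et3N, warm to 25–40 °C
Reagents that add atoms: 3-chloroperoxybenzoic acid, O=C(OO)c1cccc(Cl)c1 (supplies the oxygen of selenoxide 4 only; none of it remains in 5)
Why: Selenium oxidation followed by selenoxide syn-elimination: the ring CH2 carries the only β-hydrogens, one of them is held syn-periplanar to C–Se in the five-membered ring, and conjugation with the ester assists an elimination toward an oxygen-bearing carbon, a direction known from selenoxide routes to glycals.

Step 3
Reactants: 5 methyl 2,2-dimethyl-1,3-dioxole-4-carboxylate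
Product: 6 2,2-dimethyl-1,3-dioxole-4-carboxylic acid
Conditions: LiOH, THF–H2O, 0 °C → rt; cold 1 M HCl to pH 3–4, immediate extraction
Reagents that add atoms: lithium hydroxide, [Li+].[OH-]
Why: Saponification (BAc2) of a β-alkoxyacrylate-type methyl ester, a class routinely hydrolysed with aqueous hydroxide and re-acidified without loss of the enol ether, because the carboxyl group deactivates the alkene toward protonation.

Step 4
Reactants: 6 2,2-dimethyl-1,3-dioxole-4-carboxylic acid; 7 oxazolidin-2-one
Product: 9 3-(2,2-dimethyl-1,3-dioxole-4-carbonyl)oxazolidin-2-one, via mixed pivalic anhydride 8 (not isolated)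
Conditions: t-BuCOCl, Et3N, THF, −20 °C; then 7, LiCl, −20 °C → rt
Reagents that add atoms: pivaloyl chloride, CC(C)(C)C(=O)Cl (its acyl group is present in 8 only and leaves again)
Why: N-Acylation of an oxazolidinone through a mixed pivalic anhydride under LiCl/Et3N: the tert-butyl group steers the lithium-coordinated carbamate nitrogen to the dioxole carbonyl, and the acid-labile ketal meets neither strong base nor acid chloride conditions.

Step 5
Reactants: 9 3-(2,2-dimethyl-1,3-dioxole-4-carbonyl)oxazolidin-2-one; 10 (1E,3E)-buta-1,3-diene-1,4-diyl diacetate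
Product: 11 (1S,4R,5S,6R)-5,6-(isopropylidenedioxy)-6-(2-oxooxazolidine-3-carbonyl)cyclohex-2-ene-1,4-diyl diacetate (both acetoxy groups and C7 on one face; both ketal oxygens on the other)
Conditions: [Cu((R,R)-t-Bu-box)](SbF6)2 (20 mol %), 10 (3 equiv), 4 Å MS, CH2Cl2 (1 M), 25 → 40 °C
Reagents that add atoms: none
Why: Proposed new method: the two imide carbonyls of 9 chelate the square-planar divalent copper centre, which lowers the LUMO of the otherwise push–pull C5=C6 bond enough for a normal-demand, concerted but asynchronous [4π+2π] addition of s-cis 10, with C4–C5 bonding running ahead of C1–C6. The closest known reaction type is the bis(oxazoline)–copper-catalysed Diels–Alder reaction of 3-acryloyloxazolidin-2-one with 1-acetoxybutadiene; what has not been shown is an α-branched, α,β-dioxygenated enoyl imide or a diene oxygenated at both termini. The cyclohexene closes in this one intermolecular, suprafacial–suprafacial event, both σ bonds arising in the same transition state. C1 and C4 come out cis because both acetoxy groups are outside substituents of the E,E-diene, C5–O and C6–O come out cis because the dioxole ring locks them Z, and the endo position of the chelated acyl group puts C7 on the acetoxy face and the ring oxygens on the opposite face. The absolute configuration follows from the s-cis chelate, in which the tert-butyl group of the (R,R) ligand next to the acyl oxygen covers one face of C6, so that the diene bonds to the face from which C7, C5 and O run anticlockwise. Only endo and facial selectivity are needed, since the equivalent diene termini raise no regiochemical question, and the endo preference is reinforced by the gem-dimethyl group of 9, which would point into the diene if the heterocycle rather than the acyl group lay beneath it.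

Step 6
Reactants: 11 (1S,4R,5S,6R)-5,6-(isopropylidenedioxy)-6-(2-oxooxazolidine-3-carbonyl)cyclohex-2-ene-1,4-diyl diacetate
Product: 12 (1S,4R,5S,6R)-6-(hydroxymethyl)-5,6-(isopropylidenedioxy)cyclohex-2-ene-1,4-diol
Conditions: LiBH4 (excess), H2O (1 equiv), THF–Et2O, 0 °C → rt; aqueous work-up
Reagents that add atoms: none
Why: Reductive cleavage of an N-acyloxazolidinone to the primary alcohol with LiBH4 and concurrent ester reduction of both acetates: the α-oxygen makes the exocyclic carbonyl the most electrophilic site, so C7 is reduced before a free C1 alkoxide could trigger retro-aldol cleavage, and no stereocentre is touched.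

Step 7
Reactants: 12 (1S,4R,5S,6R)-6-(hydroxymethyl)-5,6-(isopropylidenedioxy)cyclohex-2-ene-1,4-diol
Product: 13 (1S,4R,5S,6R)-6-[(tert-butyldimethylsilyloxy)methyl]-5,6-(isopropylidenedioxy)cyclohex-2-ene-1,4-diol
Conditions: TBSCl (1.05 equiv), imidazole, CH2Cl2–DMF, −20 → 0 °C
Reagents that add atoms: tert-butyldimethylsilyl chloride, CC(C)(C)[Si](C)(C)Cl
Why: Sterically governed silylation: although neopentylic, C7–OH is the only primary hydroxyl and should react with one equivalent of the bulky chlorosilane ahead of the two secondary allylic hydroxyls at low temperature.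

Step 8
Reactants: 13 (1S,4R,5S,6R)-6-[(tert-butyldimethylsilyloxy)methyl]-5,6-(isopropylidenedioxy)cyclohex-2-ene-1,4-diol
Product: 14 (1S,4R,5S,6R)-6-[(tert-butyldimethylsilyloxy)methyl]-5,6-(isopropylidenedioxy)cyclohex-2-ene-1,4-diyl dibenzoate
Conditions: BzCl (3 equiv), pyridine, 4-(dimethylamino)pyridine (cat.), CH2Cl2, 0 °C → rt
Reagents that add atoms: benzoyl chloride, O=C(Cl)c1ccccc1
Why: Nucleophile-catalysed O-acylation of the two remaining hydroxyls, which takes place at oxygen with retention at C1 and C4 and leaves ketal, silyl ether and alkene untouched.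

Step 9
Reactants: 14 (1S,4R,5S,6R)-6-[(tert-butyldimethylsilyloxy)methyl]-5,6-(isopropylidenedioxy)cyclohex-2-ene-1,4-diyl dibenzoate
Product: 15 (1S,4R,5S,6S)-5,6-dihydroxy-6-(hydroxymethyl)cyclohex-2-ene-1,4-diyl dibenzoate (CNP0212417.1)
Conditions: CF3CO2H–H2O 9:1, CH2Cl2, 0 °C → rt
Reagents that add atoms: none
Why: Acid-catalysed hydrolysis of the ketal and the primary silyl ether in one operation: benzoates tolerate cold aqueous CF3CO2H, acid rather than base or fluoride avoids base-promoted drift of the C1 benzoate to the cis C7 hydroxyl, and every C–O bond at a stereocentre stays intact (the C6 descriptor changes only because the CIP ranking of C1 and C5 changes).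

Compound list
1 | methyl 2,2-dimethyl-1,3-dioxolane-4-carboxylate | COC(=O)C1COC(C)(C)O1 | starting material
2 | lithium enolate of 1 | [Li+].[O-]C(OC)=C1COC(C)(C)O1 | intermediate
3 | methyl 2,2-dimethyl-4-(phenylselanyl)-1,3-dioxolane-4-carboxylate (racemic) | COC(=O)C1(COC(C)(C)O1)[Se]c1ccccc1 | intermediate
4 | methyl 2,2-dimethyl-4-(phenylseleninyl)-1,3-dioxolane-4-carboxylate (selenoxide, stereoisomer mixture) | COC(=O)C1(COC(C)(C)O1)[Se](=O)c1ccccc1 | intermediate
5 | methyl 2,2-dimethyl-1,3-dioxole-4-carboxylate | COC(=O)C1=COC(C)(C)O1 | intermediate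
6 | 2,2-dimethyl-1,3-dioxole-4-carboxylic acid | OC(=O)C1=COC(C)(C)O1 | intermediate
7 | oxazolidin-2-one | O=C1NCCO1 | starting material
8 | 2,2-dimethyl-1,3-dioxole-4-carboxylic pivalic anhydride | CC(C)(C)C(=O)OC(=O)C1=COC(C)(C)O1 | intermediate
9 | 3-(2,2-dimethyl-1,3-dioxole-4-carbonyl)oxazolidin-2-one | CC1(C)OC=C(O1)C(=O)N1CCOC1=O | intermediate
10 | (1E,3E)-buta-1,3-diene-1,4-diyl diacetate | CC(=O)O/C=C/C=C/OC(C)=O | starting material
11 | (1S,4R,5S,6R)-5,6-(isopropylidenedioxy)-6-(2-oxooxazolidine-3-carbonyl)cyclohex-2-ene-1,4-diyl diacetate | CC(=O)O[C@H]1C=C[C@@H](OC(C)=O)[C@@H]2OC(C)(C)O[C@]12C(=O)N1CCOC1=O | intermediate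
12 | (1S,4R,5S,6R)-6-(hydroxymethyl)-5,6-(isopropylidenedioxy)cyclohex-2-ene-1,4-diol | O[C@H]1C=C[C@@H](O)[C@@H]2OC(C)(C)O[C@]12CO | intermediate
13 | (1S,4R,5S,6R)-6-[(tert-butyldimethylsilyloxy)methyl]-5,6-(isopropylidenedioxy)cyclohex-2-ene-1,4-diol | O[C@H]1C=C[C@@H](O)[C@@H]2OC(C)(C)O[C@]12CO[Si](C)(C)C(C)(C)C | intermediate
14 | (1S,4R,5S,6R)-6-[(tert-butyldimethylsilyloxy)methyl]-5,6-(isopropylidenedioxy)cyclohex-2-ene-1,4-diyl dibenzoate | O=C(O[C@H]1C=C[C@@H](OC(=O)c2ccccc2)[C@@H]2OC(C)(C)O[C@]12CO[Si](C)(C)C(C)(C)C)c1ccccc1 | intermediate
15 | (1S,4R,5S,6S)-5,6-dihydroxy-6-(hydroxymethyl)cyclohex-2-ene-1,4-diyl dibenzoate | O=C(O[C@H]1C=C[C@@H](OC(=O)c2ccccc2)[C@H](O)[C@@]1(O)CO)c1ccccc1 | target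

Total step count: 9. Longest linear sequence: 9 steps (1 → 15); 7 and 10 enter as purchased materials.

Steps most likely to fail

Step 5. Three things may go wrong.
- The cycloaddition may be sluggish, because two donor oxygens raise the LUMO and the α-oxygen may twist the chelate out of planarity.
- Endo or facial control may erode.
- The Lewis acid may break down the ketal.

The fallback replaces catalytic induction by a covalently bound controller and a stoichiometric, far more strongly activating cationic aluminium chelate. This is the established auxiliary-controlled Diels–Alder reaction of N-enoyl-4-benzyloxazolidinones with acyclic dienes. It sets out from acid 6. Activation as anhydride 8 and coupling with (S)-4-benzyloxazolidin-2-one (LiCl, Et3N) should give (S)-4-benzyl-3-(2,2-dimethyl-1,3-dioxole-4-carbonyl)oxazolidin-2-one F1. With Et2AlCl (1.4 equiv) and diene 10 in CH2Cl2 at −78 → −20 °C, the diene should add endo to the face opposite the benzyl group, which is the face required. The product would be (1S,4R,5S,6R)-6-[(S)-4-benzyl-2-oxooxazolidine-3-carbonyl]-5,6-(isopropylidenedioxy)cyclohex-2-ene-1,4-diyl diacetate F2, from which minor diastereomers can be removed by chromatography or crystallisation. LiBH4 as in step 6 brings the material back to the route at triol 12.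

Step 1. The enolate may undergo ring-opening β-elimination or self-condensation before it is trapped, and downstream the elimination toward the oxygen-bearing carbon may be reluctant. The fallback avoids carbanion and selenium chemistry altogether. It sets out from 1, which under Wohl–Ziegler conditions (N-bromosuccinimide, azobisisobutyronitrile, PhCF3, reflux) should be brominated at the captodative tertiary C–H to give methyl 4-bromo-2,2-dimethyl-1,3-dioxolane-4-carboxylate F3. DBU in CH2Cl2 at 0 °C then removes HBr, and the sequence rejoins the route at dioxole ester 5.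

Step 6. Hydride may attack the ring carbonyl of the oxazolidinone (endocyclic opening) because the acyl carbon hangs on the fully substituted C6, and acetate cleavage may be incomplete. The fallback removes the heterocycle hydrolytically and reduces afterwards. It sets out from 11. LiOOH (LiOH, H2O2, THF–H2O, 0 °C) is the nucleophile known to choose the exocyclic carbonyl even of hindered imides. Continued exposure to LiOH to remove the acetates, followed by a Na2SO3 quench, should give (1S,4R,5S,6R)-1,4-dihydroxy-5,6-(isopropylidenedioxy)cyclohex-2-ene-6-carboxylic acid F4. LiAlH4 in THF then reduces the carboxyl group, and the route is rejoined at triol 12.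

Further compounds
F1 | step 5 | (S)-4-benzyl-3-(2,2-dimethyl-1,3-dioxole-4-carbonyl)oxazolidin-2-one | CC1(C)OC=C(O1)C(=O)N1[C@@H](Cc2ccccc2)COC1=O
F2 | step 5 | (1S,4R,5S,6R)-6-[(S)-4-benzyl-2-oxooxazolidine-3-carbonyl]-5,6-(isopropylidenedioxy)cyclohex-2-ene-1,4-diyl diacetate | CC(=O)O[C@H]1C=C[C@@H](OC(C)=O)[C@@H]2OC(C)(C)O[C@]12C(=O)N1[C@@H](Cc2ccccc2)COC1=O
F3 | step 1 | methyl 4-bromo-2,2-dimethyl-1,3-dioxolane-4-carboxylate (racemic) | COC(=O)C1(Br)COC(C)(C)O1
F4 | step 6 | (1S,4R,5S,6R)-1,4-dihydroxy-5,6-(isopropylidenedioxy)cyclohex-2-ene-6-carboxylic acid | O[C@H]1C=C[C@@H](O)[C@@H]2OC(C)(C)O[C@]12C(=O)O
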